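## Retrosynthetic overview

1. Endgame on the intact skeleton: free O6, oxidise the C15 methyl of an isopropenyl group to the enal, and acylate O9 with angelic acid.
2. The γ-lactone is the last ring formed. O8 is released from an 8,9-acetonide and closes onto the C12 ester while O6 is masked.
3. Key step, which forms the cyclohexane: the C6–C7 bond. C7, the β-carbon of an enoate, is made nucleophilic as a 2-(methoxycarbonyl)allylindium (a homoenolate, d3) and attacks the C6 aldehyde. This sets C6 and C7.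
4. The open-chain precursor comes from a Baylis–Hillman reaction and SN2′ bromination at C7 of a dialdehyde. The vicinal C5/C10 centres come from an Ireland–Claisen rearrangement of a Z-allylic senecioate.
5. C8 and C9 come from D-erythronolactone acetonide. The Z-alkene comes from a hydroxyl-directed carbomagnesiation of an alkyne.

Assumption: elemanolide numbering is used. C10 is the quaternary carbon, C1=C2 its vinyl and C14 its methyl. C5 bears C4(=C3)C15, C6 is the carbinol, and C7 bears C11(=C13)C12. C8 is the lactone carbinol and C9 the ester carbinol. β is the face of C14. The lactol is used as an anomeric mixture and the Baylis–Hillman alcohol as a mixture of carbinol epimers.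

## Route

Step 1
Reactants: 1 (−)-2,3-O-isopropylidene-D-erythronolactone
Product: 2 2,3-O-isopropylidene-D-erythrose (lactol)
Conditions: DIBAL-H (1.1 equiv), CH2Cl2, −78 °C; Rochelle salt
Reagents that add atoms: none
Why: DIBAL-H reduction of a γ-lactone stops at the aluminium hemiacetal at −78 °C (partial lactone reduction), and the two chiral-pool centres that become C8 and C9 are not touched.

Step 2
Reactants: 2 2,3-O-isopropylidene-D-erythrose (lactol)
Product: 3 [(4R,5S)-5-ethynyl-2,2-dimethyl-1,3-dioxolan-4-yl]methanol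
Conditions: Bestmann–Ohira reagent, K2CO3, MeOH, 0 °C to 40 °C
Reagents that add atoms: dimethyl (1-diazo-2-oxopropyl)phosphonate CC(=O)C(=[N+]=[N-])P(=O)(OC)OC
Why: Ohira–Bestmann (Seyferth–Gilbert) homologation intercepts the open hydroxy-aldehyde tautomer of the lactol and turns CHO into C≡CH faster than the cis-dioxolane α-centre can epimerise, which also releases the C7 hydroxyl.

Step 3
Reactants: 3 [(4R,5S)-5-ethynyl-2,2-dimethyl-1,3-dioxolan-4-yl]methanol
Product: 4 3-[(4S,5R)-5-(hydroxymethyl)-2,2-dimethyl-1,3-dioxolan-4-yl]prop-2-yn-1-ol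
Conditions: n-BuLi (2.2 equiv), THF, −78 °C; (CH2O)n, to rt; H2O
Reagents that add atoms: paraformaldehyde (reacts as formaldehyde) C=O
Why: Double deprotonation gives the alkoxide/acetylide dianion and only the acetylide adds to formaldehyde (alkynylation of an aldehyde), which supplies C1 and the propargylic hydroxyl that steers step 4.

Step 4
Reactants: 4 3-[(4S,5R)-5-(hydroxymethyl)-2,2-dimethyl-1,3-dioxolan-4-yl]prop-2-yn-1-ol
Product: 5 (2Z)-3-[(4S,5R)-5-(hydroxymethyl)-2,2-dimethyl-1,3-dioxolan-4-yl]but-2-en-1-ol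
Conditions: Fe(acac)3 (15 mol %), MeMgBr (5 equiv), THF, 0 °C; H2O
Reagents that add atoms: methylmagnesium bromide C[Mg]Br
Why: Alkoxide-directed iron-catalysed syn-carbomagnesiation puts magnesium on the proximal carbon (five-membered chelate) and methyl on the distal one, so protonolysis gives the Z-trisubstituted alkene (C9 cis to C1) on which the relative and facial selectivity of step 6 depend.

Step 5
Reactants: 5 (2Z)-3-[(4S,5R)-5-(hydroxymethyl)-2,2-dimethyl-1,3-dioxolan-4-yl]but-2-en-1-ol; 6 3-methylbut-2-enoyl chloride (senecioyl chloride)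
Product: 7 bis(3-methylbut-2-enoate) of diol 5
Conditions: 6 (2.4 equiv), pyridine, CH2Cl2, 0 °C
Reagents that add atoms: 3-methylbut-2-enoyl chloride (6) CC(C)=CC(=O)Cl
Why: Simple O-acylation (pyridine instead of a trialkylamine avoids the vinylketene pathway and deconjugation) esterifies both primary alcohols and saves a protecting group, because the non-allylic ester is a spectator in step 6 and is cleaved in step 7.

Step 6
Reactants: 7 bis(3-methylbut-2-enoate) of diol 5
Product: 10 (2S,3S)-3-[(4S,5R)-2,2-dimethyl-5-{[(3-methylbut-2-enoyl)oxy]methyl}-1,3-dioxolan-4-yl]-3-methyl-2-(prop-1-en-2-yl)pent-4-enoic acid, via bis(silyl ketene acetal) 8 (not isolated), via trimethylsilyl ester 9 (not isolated)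
Conditions: LDA (2.6 equiv), TMSCl (3 equiv), THF/DMPU, −78 °C to rt; 1 M HCl
Reagents that add atoms: none
Why: Ireland–Claisen rearrangement: γ-deprotonation of the s-cis senecioate gives the Z(O)-silyl dienolate, the chair transition state with the Z-alkene (C14 and C4 equatorial, C9 axial) fixes the C5/C10 relationship, and A1,3 strain (H9 eclipsing C2=C10, the bulky C8 branch anti to the incoming carbon, the small O9 next to C14) fixes both new centres relative to C9.

Step 7
Reactants: 10 the pentenoic acid of step 6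
Product: 11 (2S,3S)-3-[(4S,5R)-5-(hydroxymethyl)-2,2-dimethyl-1,3-dioxolan-4-yl]-3-methyl-2-(prop-1-en-2-yl)pent-4-en-1-ol
Conditions: LiAlH4 (excess), Et2O, 0 °C; aqueous work-up
Reagents that add atoms: none
Why: LiAlH4 reduces the carboxylic acid and cleaves the spectator ester in one operation without touching the isolated alkenes, the acetonide or any stereocentre.

Step 8
Reactants: 11 the diol of step 7
Product: 12 (2S,3S)-3-[(4S,5S)-5-formyl-2,2-dimethyl-1,3-dioxolan-4-yl]-3-methyl-2-(prop-1-en-2-yl)pent-4-enal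
Conditions: Dess–Martin periodinane (2.4 equiv), CH2Cl2, 0 °C to rt
Reagents that add atoms: none
Why: Dess–Martin oxidation is neutral and fast, so both primary alcohols become aldehydes without epimerising C5 or C8 and without moving the β,γ-double bond into conjugation.

Step 9
Reactants: 12 the dialdehyde of step 8; 13 methyl acrylate
Product: 14 methyl 2-[{(4R,5S)-5-[(3S,4S)-4-formyl-3,5-dimethylhexa-1,5-dien-3-yl]-2,2-dimethyl-1,3-dioxolan-4-yl}(hydroxy)methyl]prop-2-enoate
Conditions: 13 (5 equiv), quinuclidine (0.25 equiv), MeOH (2 equiv), 0 °C to rt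
Reagents that add atoms: methyl acrylate (13) C=CC(=O)OC
Why: The Morita–Baylis–Hillman reaction depends strongly on aldehyde sterics and electrophilicity, so the unhindered α-alkoxy aldehyde (C7) reacts while the aldehyde flanked by the C5 branch and the C10 quaternary carbon does not, and the new carbinol centre does not matter because step 10 erases it.

Step 10
Reactants: 14 the Baylis–Hillman alcohol of step 9
Product: 15 methyl (2Z)-2-(bromomethyl)-3-{(4R,5S)-5-[(3S,4S)-4-formyl-3,5-dimethylhexa-1,5-dien-3-yl]-2,2-dimethyl-1,3-dioxolan-4-yl}prop-2-enoate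
Conditions: NBS (1.3 equiv), Me2S (1.5 equiv), CH2Cl2, 0 °C to rt
Reagents that add atoms: N-bromosuccinimide O=C1CCC(=O)N1Br
Why: The sulfonium reagent activates the allylic hydroxyl and bromide attacks in the SN2′ sense (allylic transposition of a Baylis–Hillman alcohol), giving the preferred Z-2-(bromomethyl)enoate in which C8 is cis to CH2Br.

Step 11 (key step)
Reactants: 15 the Z-bromomethyl enoate aldehyde of step 10
Product: 17 methyl 6β-hydroxy-8α,9α-isopropylidenedioxyelema-1,3,11(13)-trien-12-oate (5S,6S,7S,8R,9S,10S), via allylindium species 16 (not isolated)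
Conditions: In powder (2 equiv), THF/H2O 1:1, 0.005 M, rt
Reagents that add atoms: none
Why: Intramolecular indium Barbier allylation (Dreiding–Schmidt type): reductive metalation turns C7, normally the electrophilic β-carbon of the enoate, into the nucleophilic γ-terminus of a 2-(methoxycarbonyl)allylindium (a homoenolate d3 equivalent) that attacks the equally electrophilic C6 aldehyde through a chair/chair Zimmerman–Traxler array in which H8 eclipses C7=C11 (A1,3 strain), the isopropenyl, vinyl and O8 groups are equatorial and the Z-allyl geometry forces the indium-bound oxygen axial, which sets 7β-C11 and 6β-OH, while water protonates the alkoxide before it can lactonise.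

Step 12
Reactants: 17 the cyclised hydroxy ester of step 11
Product: 18 methyl 6β-(tert-butyldimethylsilyloxy)-8α,9α-isopropylidenedioxyelema-1,3,11(13)-trien-12-oate
Conditions: TBSOTf (1.5 equiv), 2,6-lutidine (3 equiv), CH2Cl2, −20 °C to 0 °C
Reagents that add atoms: tert-butyldimethylsilyl triflate CC(C)(C)[Si](C)(C)OS(=O)(=O)C(F)(F)F
Why: Silyl triflate silylation reaches even this axial, doubly flanked hydroxyl, and O6 must be masked now because the cis-6,12-lactone is the thermodynamic sink once the ester meets acid.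

Step 13
Reactants: 18 the TBS ether of step 12
Product: 20 6β-(tert-butyldimethylsilyloxy)-9α-hydroxyelema-1,3,11(13)-trien-12,8α-olide, via diol ester 19 (not isolated)
Conditions: AcOH/H2O 4:1, 55 °C
Reagents that add atoms: none
Why: Aqueous acetic acid hydrolyses the cis-fused acetonide but not the hindered secondary TBS ether, and of the two hydroxyls set free only the equatorial O8 is γ to the ester, so it closes the trans-fused α-methylene-γ-lactone (acid-catalysed lactonisation) and leaves O9-H as the only free hydroxyl.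

Step 14
Reactants: 20 the hydroxy lactone of step 13; 21 angelic acid [(2Z)-2-methylbut-2-enoic acid]
Product: 23 9α-angeloyloxy-6β-(tert-butyldimethylsilyloxy)elema-1,3,11(13)-trien-12,8α-olide, via mixed anhydride 22 (not isolated)
Conditions: 21, 2,4,6-trichlorobenzoyl chloride, Et3N, toluene, rt; then 20, 80 °C (no DMAP)
Reagents that add atoms: angelic acid (21) C/C=C(/C)C(=O)O
Why: Yamaguchi-type mixed-anhydride acylation without DMAP transfers the angeloyl group to hindered secondary alcohols with retention of the Z geometry, and O9-H is the only acylable site.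

Step 15
Reactants: 23 the angelate of step 14
Product: 24 9α-angeloyloxy-6β-(tert-butyldimethylsilyloxy)-15-oxoelema-1,3,11(13)-trien-12,8α-olide
Conditions: SeO2 (1.5 equiv), 1,4-dioxane, 80 °C
Reagents that add atoms: selenium dioxide O=[Se]=O
Why: Selenium dioxide allylic oxidation (ene reaction then [2,3]-shift) picks the isopropenyl group, the only electron-rich alkene with allylic hydrogens, and attacks its methyl rather than C5-H because that C–H lies in the alkene plane, while the vinyl group has no allylic hydrogen and the acrylate and angelate alkenes are electron-poor.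

Step 16
Reactants: 24 the silylated enal of step 15
Product: 25 9α-angeloyloxy-6β-hydroxy-15-oxoelema-1,3,11(13)-trien-12,8α-olide (5R,6S,7S,8R,9S,10S), the target
Conditions: HF·pyridine, THF, 0 °C to rt
Reagents that add atoms: none
Why: Fluoride-mediated desilylation under mildly acidic, non-basic conditions frees O6-H without Michael addition, angelate isomerisation or base-induced translactonisation to the 6,12-olide.

## Compound list

1 | (−)-2,3-O-isopropylidene-D-erythronolactone, (3aR,6aR) | O=C1[C@@H]2OC(C)(C)O[C@@H]2CO1 | starting material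
2 | 2,3-O-isopropylidene-D-erythrose, lactol, anomeric mixture | OC1[C@@H]2OC(C)(C)O[C@@H]2CO1 | intermediate
3 | [(4R,5S)-5-ethynyl-2,2-dimethyl-1,3-dioxolan-4-yl]methanol | C#C[C@@H]1OC(C)(C)O[C@@H]1CO | intermediate
4 | 3-[(4S,5R)-5-(hydroxymethyl)-2,2-dimethyl-1,3-dioxolan-4-yl]prop-2-yn-1-ol | OCC#C[C@@H]1OC(C)(C)O[C@@H]1CO | intermediate
5 | (2Z)-3-[(4S,5R)-5-(hydroxymethyl)-2,2-dimethyl-1,3-dioxolan-4-yl]but-2-en-1-ol | OC/C=C(/C)[C@@H]1OC(C)(C)O[C@@H]1CO | intermediate
6 | 3-methylbut-2-enoyl chloride | CC(C)=CC(=O)Cl | starting material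
7 | bis(3-methylbut-2-enoate) of 5 | CC(C)=CC(=O)OC/C=C(/C)[C@@H]1OC(C)(C)O[C@@H]1COC(=O)C=C(C)C | intermediate
8 | bis(trimethylsilyl ketene acetal) of 7, both Z(O) | C=C(C)/C=C(\O[Si](C)(C)C)OC/C=C(/C)[C@@H]1OC(C)(C)O[C@@H]1CO/C(O[Si](C)(C)C)=C/C(C)=C | intermediate
9 | trimethylsilyl ester of the rearranged acid, spectator ketene acetal still in place | C[Si](C)(C)OC(=O)[C@@H](C(C)=C)[C@](C)(C=C)[C@@H]1OC(C)(C)O[C@@H]1CO/C(O[Si](C)(C)C)=C/C(C)=C | intermediate
10 | (2S,3S)-3-[(4S,5R)-2,2-dimethyl-5-{[(3-methylbut-2-enoyl)oxy]methyl}-1,3-dioxolan-4-yl]-3-methyl-2-(prop-1-en-2-yl)pent-4-enoic acid | OC(=O)[C@@H](C(C)=C)[C@](C)(C=C)[C@@H]1OC(C)(C)O[C@@H]1COC(=O)C=C(C)C | intermediate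
11 | (2S,3S)-3-[(4S,5R)-5-(hydroxymethyl)-2,2-dimethyl-1,3-dioxolan-4-yl]-3-methyl-2-(prop-1-en-2-yl)pent-4-en-1-ol | OC[C@@H](C(C)=C)[C@](C)(C=C)[C@@H]1OC(C)(C)O[C@@H]1CO | intermediate
12 | (2S,3S)-3-[(4S,5S)-5-formyl-2,2-dimethyl-1,3-dioxolan-4-yl]-3-methyl-2-(prop-1-en-2-yl)pent-4-enal | O=C[C@@H](C(C)=C)[C@](C)(C=C)[C@@H]1OC(C)(C)O[C@@H]1C=O | intermediate
13 | methyl acrylate | C=CC(=O)OC | starting material
14 | Baylis–Hillman alcohol at C7, carbinol epimers | O=C[C@@H](C(C)=C)[C@](C)(C=C)[C@@H]1OC(C)(C)O[C@@H]1C(O)C(=C)C(=O)OC | intermediate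
15 | methyl (2Z)-2-(bromomethyl)-3-{(4R,5S)-5-[(3S,4S)-4-formyl-3,5-dimethylhexa-1,5-dien-3-yl]-2,2-dimethyl-1,3-dioxolan-4-yl}prop-2-enoate | O=C[C@@H](C(C)=C)[C@](C)(C=C)[C@@H]1OC(C)(C)O[C@@H]1/C=C(\CBr)C(=O)OC | intermediate
16 | (Z)-2-(methoxycarbonyl)allylindium species, drawn as the monomeric RInBr2 form of the sesquibromide | O=C[C@@H](C(C)=C)[C@](C)(C=C)[C@@H]1OC(C)(C)O[C@@H]1/C=C(\C[In](Br)Br)C(=O)OC | intermediate
17 | methyl 6β-hydroxy-8α,9α-isopropylidenedioxyelema-1,3,11(13)-trien-12-oate (5αH,7αH,8βH,9βH,10β-Me) | C=C[C@]1(C)[C@@H]2OC(C)(C)O[C@@H]2[C@@H](C(=C)C(=O)OC)[C@@H](O)[C@H]1C(C)=C | intermediate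
18 | 6-O-TBS ether of 17 | C=C[C@]1(C)[C@@H]2OC(C)(C)O[C@@H]2[C@@H](C(=C)C(=O)OC)[C@@H](O[Si](C)(C)C(C)(C)C)[C@H]1C(C)=C | intermediate
19 | methyl 6β-(TBS-oxy)-8α,9α-dihydroxyelema-1,3,11(13)-trien-12-oate | C=C[C@]1(C)[C@H](O)[C@H](O)[C@@H](C(=C)C(=O)OC)[C@@H](O[Si](C)(C)C(C)(C)C)[C@H]1C(C)=C | intermediate
20 | 6β-(TBS-oxy)-9α-hydroxyelema-1,3,11(13)-trien-12,8α-olide | C=C[C@]1(C)[C@H](O)[C@@H]2OC(=O)C(=C)[C@H]2[C@@H](O[Si](C)(C)C(C)(C)C)[C@H]1C(C)=C | intermediate
21 | angelic acid, (2Z)-2-methylbut-2-enoic acid | C/C=C(/C)C(=O)O | starting material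
22 | angelic 2,4,6-trichlorobenzoic anhydride | C/C=C(/C)C(=O)OC(=O)c1c(Cl)cc(Cl)cc1Cl | intermediate
23 | 9α-angeloyloxy-6β-(TBS-oxy)elema-1,3,11(13)-trien-12,8α-olide | C=C[C@]1(C)[C@H](OC(=O)/C(C)=C\C)[C@@H]2OC(=O)C(=C)[C@H]2[C@@H](O[Si](C)(C)C(C)(C)C)[C@H]1C(C)=C | intermediate
24 | 9α-angeloyloxy-6β-(TBS-oxy)-15-oxoelema-1,3,11(13)-trien-12,8α-olide | C=C[C@]1(C)[C@H](OC(=O)/C(C)=C\C)[C@@H]2OC(=O)C(=C)[C@H]2[C@@H](O[Si](C)(C)C(C)(C)C)[C@H]1C(=C)C=O | intermediate
25 | 9α-angeloyloxy-6β-hydroxy-15-oxoelema-1,3,11(13)-trien-12,8α-olide (CNP0320538.1) | C=C[C@]1(C)[C@H](OC(=O)/C(C)=C\C)[C@@H]2OC(=O)C(=C)[C@H]2[C@@H](O)[C@H]1C(=C)C=O | target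

## Step count

Total step count: 16. Longest linear sequence: 16 (1 to 25). Compounds 6, 13 and 21 are bought.

## Steps most likely to fail

**Step 11 (ring closure).**
- Risks: the axial C6–O bond sits 1,3-diaxial to C14. An E/Z-equilibrating allylmetal could therefore close through the all-equatorial array and give the 6α-alcohol. The metal alkoxide could also lactonise.
- Fallback, from 15 back to 17: C6 is no longer set in the C–C bond formation.
- Closure of 15 with CrCl2 in THF (Nozaki–Hiyama type, anti-selective) gives methyl 6α-hydroxy-8α,9α-isopropylidenedioxyelema-1,3,11(13)-trien-12-oate F1.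
- Dess–Martin oxidation of F1 (or of any C6 epimer mixture) gives methyl 8α,9α-isopropylidenedioxy-6-oxoelema-1,3,11(13)-trien-12-oate F2.
- NaBH4/CeCl3 in MeOH at −78 °C then delivers hydride from the α face, opposite the axial C14 methyl, and returns the 6β-alcohol 17.

**Step 9 (one aldehyde out of two).**
- Risks: the amine catalyst could epimerise C8 or C5, conjugate the β,γ-unsaturated aldehyde, or trigger an intramolecular aldol reaction of the 1,6-dialdehyde.
- Fallback, from 11 back to 15: the sensitive C6 aldehyde is not made until after the Baylis–Hillman step.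
- TEMPO/PhI(OAc)2 (1 equiv) oxidises the less hindered C7 carbinol of 11 to (4S,5S)-5-[(3S,4S)-4-(hydroxymethyl)-3,5-dimethylhexa-1,5-dien-3-yl]-2,2-dimethyl-1,3-dioxolane-4-carbaldehyde F3.
- The Baylis–Hillman reaction with 13 gives the C6-hydroxy Baylis–Hillman diol F4.
- NBS/Me2S (2.5 equiv) followed by Et3N then does two jobs in one flask. The allylic alkoxysulfonium collapses by SN2′ to the Z-bromide, and the primary one is oxidised in the Corey–Kim sense to the aldehyde. The product is 15.

**Step 4 (directed carbomagnesiation).**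
- Risks: the polyoxygenated dialkoxide may poison the iron catalyst or react sluggishly.
- Fallback, from 3 back to 5: the methyl group is brought in by conjugate addition instead.
- n-BuLi (2.2 equiv) and ClCO2Me (2.2 equiv) convert 3 into methyl 4-[(4S,5R)-5-{[(methoxycarbonyl)oxy]methyl}-2,2-dimethyl-1,3-dioxolan-4-yl]but-2-ynoate F5.
- Me2CuLi at −78 °C adds syn, and protonation gives methyl (2Z)-3-[(4S,5R)-5-{[(methoxycarbonyl)oxy]methyl}-2,2-dimethyl-1,3-dioxolan-4-yl]but-2-enoate F6.
- Excess DIBAL-H reduces the ester and removes the carbonate to give 5.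

Further compounds
F1 | step 11 | methyl 6α-hydroxy-8α,9α-isopropylidenedioxyelema-1,3,11(13)-trien-12-oate | C=C[C@]1(C)[C@@H]2OC(C)(C)O[C@@H]2[C@@H](C(=C)C(=O)OC)[C@H](O)[C@H]1C(C)=C
F2 | step 11 | methyl 8α,9α-isopropylidenedioxy-6-oxoelema-1,3,11(13)-trien-12-oate | C=C[C@]1(C)[C@@H]2OC(C)(C)O[C@@H]2[C@@H](C(=C)C(=O)OC)C(=O)[C@H]1C(C)=C
F3 | step 9 | (4S,5S)-5-[(3S,4S)-4-(hydroxymethyl)-3,5-dimethylhexa-1,5-dien-3-yl]-2,2-dimethyl-1,3-dioxolane-4-carbaldehyde | OC[C@@H](C(C)=C)[C@](C)(C=C)[C@@H]1OC(C)(C)O[C@@H]1C=O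
F4 | step 9 | C6-hydroxy Baylis–Hillman diol (carbinol epimers at C7) | OC[C@@H](C(C)=C)[C@](C)(C=C)[C@@H]1OC(C)(C)O[C@@H]1C(O)C(=C)C(=O)OC
F5 | step 4 | methyl 4-[(4S,5R)-5-{[(methoxycarbonyl)oxy]methyl}-2,2-dimethyl-1,3-dioxolan-4-yl]but-2-ynoate | COC(=O)C#C[C@@H]1OC(C)(C)O[C@@H]1COC(=O)OC
F6 | step 4 | methyl (2Z)-3-[(4S,5R)-5-{[(methoxycarbonyl)oxy]methyl}-2,2-dimethyl-1,3-dioxolan-4-yl]but-2-enoate | COC(=O)/C=C(/C)[C@@H]1OC(C)(C)O[C@@H]1COC(=O)OC
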